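**Plan**
- The nine O-methyl groups are cut last. The E-stilbene is then cut at the aryl–vinyl bond on C5 of unit A (the 7-hydroxy dihydrobenzofuran), giving a 5-bromide of unit A and a 6-vinyl derivative of the B–C pair.
- Unit B (central dihydrobenzofuran, C3 bonded to C4 of terminal unit C) is cut at C3–C3a and O1–C2. Its benzo ring carries no oxygen other than O1, so O1–C7a–C3a is the enol oxygen and α-carbon of methyl 3,5-dioxocyclohexane-1-carboxylate; the second carbonyl (C4) is removed on aromatisation and the ester carbon (on C6) becomes the stilbene carbon.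
- Forward: the furan ring of unit C closes first (dirhodium-carbene C–H insertion) and a Suzuki coupling adds the 4-methoxystyryl arm. The anodic annulation closes the furan ring of unit B, and reduction, dehydration and dehydrogenation make its benzo ring. A Heck reaction then joins unit A, whose furan ring is made in the same way as that of unit C.
- Stereochemistry: C3 of units A and C (both S) comes from the chiral dirhodium catalyst, and C2 of each (S) from acid equilibration to the trans isomer. C3 of unit B (R) is induced by C3 of unit C in the annulation, and C2 (R) follows from trans ring closure. Both alkenes are E by construction.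

Key step: step 10

Assumption: Rh2(S-PTAD)4 is taken to give the (2R,3S)-cis insertion product in step 20; if the sense of induction is the opposite for this substrate, the mirror-image catalyst Rh2(R-PTAD)4 is used in that step and nothing else changes.

Abbreviation used in names: ArC = (2S,3S)-3-(3,5-dimethoxyphenyl)-6-methoxy-2-(4-methoxyphenyl)-2,3-dihydrobenzofuran-4-yl (the aryl group of unit C). Rh2(S-PTAD)4 = dirhodium tetrakis[(S)-(1-adamantyl)(phthalimido)acetate].

**Unit C and its stilbene**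

Step 1
Reactants: 1 2-bromo-4,6-dimethoxybenzaldehyde
Product: 2 2-bromo-6-hydroxy-4-methoxybenzaldehyde
Conditions: BCl3 (1.2 equiv), CH2Cl2, −78 → 0 °C; then H2O
Reagents that add atoms: none
Why: Chelation-directed Lewis-acid ether cleavage, in which BCl3 bound to the formyl oxygen delivers chloride only to the ortho methoxy group and leaves the para one intact.

Step 2
Reactants: 2 2-bromo-6-hydroxy-4-methoxybenzaldehyde; 3 4-methoxybenzyl chloride
Product: 4 2-bromo-4-methoxy-6-(4-methoxybenzyloxy)benzaldehyde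
Conditions: K2CO3, nBu4NI (cat.), DMF, 60 °C
Reagents that add atoms: none
Why: Williamson etherification of the acidic ortho-formyl phenol installs the benzylic CH2 that later becomes C2 of unit C.

Step 3
Reactants: 5 1-bromo-3,5-dimethoxybenzene
Product: 6 3,5-dimethoxyphenylmagnesium bromide (titrated THF solution, kept under Ar)
Conditions: Mg turnings, I2 (cat.), THF, rt → 40 °C
Reagents that add atoms: magnesium, [Mg]
Why: Grignard formation by oxidative insertion of magnesium into the aryl C–Br bond, which proceeds normally for this electron-rich aryl bromide in THF; one batch of the solution serves steps 4 and 17.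

Step 4
Reactants: 4 2-bromo-4-methoxy-6-(4-methoxybenzyloxy)benzaldehyde; 6 3,5-dimethoxyphenylmagnesium bromide
Product: 7 [2-bromo-4-methoxy-6-(4-methoxybenzyloxy)phenyl](3,5-dimethoxyphenyl)methanol (racemic)
Conditions: 6 (1.2 equiv, THF solution), THF, 0 °C; then H2O
Reagents that add atoms: none
Why: Grignard addition to the aldehyde is fast at 0 °C, where the aryl bromide of 4 does not exchange with an arylmagnesium reagent, and the carbinol centre is removed in the next step.

Step 5
Reactants: 7 [2-bromo-4-methoxy-6-(4-methoxybenzyloxy)phenyl](3,5-dimethoxyphenyl)methanol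
Product: 8 [2-bromo-4-methoxy-6-(4-methoxybenzyloxy)phenyl](3,5-dimethoxyphenyl)methanone
Conditions: Dess–Martin periodinane, CH2Cl2, rt
Reagents that add atoms: none
Why: Dess–Martin oxidation converts the hindered benzhydrol to the benzophenone under neutral conditions that spare the 4-methoxybenzyl ether.

Step 6
Reactants: 8 [2-bromo-4-methoxy-6-(4-methoxybenzyloxy)phenyl](3,5-dimethoxyphenyl)methanone
Product: 9 [2-bromo-4-methoxy-6-(4-methoxybenzyloxy)phenyl](3,5-dimethoxyphenyl)methanone hydrazone (E/Z mixture)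
Conditions: N2H4·H2O (20 equiv), AcOH (cat.), n-BuOH, 110 °C
Reagents that add atoms: hydrazine (used as the monohydrate), NN
Why: Hydrazone condensation, driven by excess hydrazine, acid catalysis and heat because the ketone is di-ortho-substituted; both hydrazone isomers lead to the same diazo compound.

Step 7
Reactants: 9 [2-bromo-4-methoxy-6-(4-methoxybenzyloxy)phenyl](3,5-dimethoxyphenyl)methanone hydrazone
Product: 11 (2R,3S)-4-bromo-3-(3,5-dimethoxyphenyl)-6-methoxy-2-(4-methoxyphenyl)-2,3-dihydrobenzofuran (cis), via diaryldiazomethane 10 (not isolated)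
Conditions: MnO2 (8 equiv), MeCN, 0 °C; then Rh2(PTAD)4 (1 mol %, the enantiomer that gives 3S), 0 °C → rt
Reagents that add atoms: none
Why: MnO2 dehydrogenates the hydrazone to the donor/donor diazo compound, whose dirhodium carbene undergoes enantioselective intramolecular C–H insertion into the benzylic C–H bond next to oxygen (five-membered ring); the chiral carboxylate ligands set C3 (S) and the concerted insertion places the two aryl groups cis (2R).

Step 8
Reactants: 11 (2R,3S)-4-bromo-3-(3,5-dimethoxyphenyl)-6-methoxy-2-(4-methoxyphenyl)-2,3-dihydrobenzofuran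
Product: 12 (2S,3S)-4-bromo-3-(3,5-dimethoxyphenyl)-6-methoxy-2-(4-methoxyphenyl)-2,3-dihydrobenzofuran (trans)
Conditions: CF3CO2H, CH2Cl2, 0 °C → rt
Reagents that add atoms: none
Why: Acid-catalysed epimerisation by reversible heterolysis of the C2–O1 bond to the 4-methoxybenzylic cation and re-closure by the phenol, which equilibrates C2 to the more stable trans isomer (2S) while C3, which does not ionise, keeps the configuration set in step 7.

Step 9
Reactants: 12 (2S,3S)-4-bromo-3-(3,5-dimethoxyphenyl)-6-methoxy-2-(4-methoxyphenyl)-2,3-dihydrobenzofuran; 13 (E)-2-(4-methoxyphenyl)vinylboronic acid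
Product: 14 (2S,3S)-3-(3,5-dimethoxyphenyl)-6-methoxy-2-(4-methoxyphenyl)-4-[(E)-2-(4-methoxyphenyl)ethenyl]-2,3-dihydrobenzofuran
Conditions: Pd(OAc)2 (5 mol %), SPhos (10 mol %), K3PO4, toluene/H2O, 80 °C
Reagents that add atoms: none
Why: Suzuki–Miyaura coupling with a bulky biarylphosphine tolerates the peri-hindered aryl bromide and transfers the alkenyl group with retention of the E geometry.

**Unit B by annulation and aromatisation**

Step 10
Reactants: 14 (2S,3S)-3-(3,5-dimethoxyphenyl)-6-methoxy-2-(4-methoxyphenyl)-4-[(E)-2-(4-methoxyphenyl)ethenyl]-2,3-dihydrobenzofuran; 15 methyl 3,5-dioxocyclohexane-1-carboxylate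
Product: 16 methyl (2R,3R)-3-ArC-2-(4-methoxyphenyl)-4-oxo-2,3,4,5,6,7-hexahydrobenzofuran-6-carboxylate (both C6 epimers)
Conditions: Mn(OAc)2·4H2O (20 mol %), 15 (2 equiv), NaOAc, AcOH/EtOAc 3:1, graphite anode, Pt cathode, divided cell, constant current (about 2.5 F per mol of 14), 50 °C, N2
Reagents that add atoms: none
Why: Trivalent manganese, regenerated at the anode from Mn(OAc)2, oxidises the enol of 15 to an electrophilic α-radical that adds to the alkene carbon of 14 bonded to C4 of unit C (the terminus remote from the 4-methoxyphenyl donor); the resulting 4-methoxybenzylic radical is oxidised to the cation and captured by the enol oxygen, so C3–C3a and O1–C2 of unit B form in one operation. The closest known reaction type is the oxidative [3+2] annulation of cyclic 1,3-diones with styrenes and stilbenes to 2,3-dihydrofurans, mediated by Mn(OAc)3 or by anodically regenerated trivalent manganese. The dihydrofuran ring of unit B closes by 5-exo-trig attack of the enol oxygen on the quinonoid benzylic carbon. C3 of unit B (R) is controlled by the C3 stereocentre of unit C: in the conformer that turns the alkene C–H toward C3 of unit C and the anisyl-bearing carbon away from it, the 3,5-dimethoxyphenyl group covers one face of the reacting carbon and the radical should enter anti to it, which by model analysis gives the required 3R centre. C2 of unit B (R) is set in the ring closure, which places the 4-methoxyphenyl group trans to the bulky C3 substituent, while the C6 centre forms as a mixture and is erased in step 12. The step needs regioselectivity (secured by the much greater stability of the 4-methoxybenzylic radical and cation over the meta-dioxygenated benzylic alternative), chemoselectivity for the dione over the electron-rich arenes (secured by the low potential at which the mediator turns over) and facial selectivity (secured only by the shielding described).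

Step 11
Reactants: 16 methyl (2R,3R)-3-ArC-2-(4-methoxyphenyl)-4-oxo-2,3,4,5,6,7-hexahydrobenzofuran-6-carboxylate
Product: 17 methyl (2R,3R)-3-ArC-4-hydroxy-2-(4-methoxyphenyl)-2,3,4,5,6,7-hexahydrobenzofuran-6-carboxylate (C4/C6 epimer mixture)
Conditions: NaBH4, CeCl3·7H2O, MeOH/THF, −20 → 0 °C; NaHCO3 work-up
Reagents that add atoms: none
Why: Luche reduction, in which CeCl3 activates the vinylogous ester carbonyl for clean 1,2-hydride addition while the methyl ester is untouched; the new carbinol centre is lost in the next step.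

Step 12
Reactants: 17 methyl (2R,3R)-3-ArC-4-hydroxy-2-(4-methoxyphenyl)-2,3,4,5,6,7-hexahydrobenzofuran-6-carboxylate
Product: 19 methyl (2R,3R)-3-ArC-2-(4-methoxyphenyl)-2,3-dihydrobenzofuran-6-carboxylate, via dienol ether 18 (not isolated)
Conditions: camphorsulfonic acid (10 mol %), 4 Å molecular sieves, toluene, 0 °C → rt; then DDQ (1.1 equiv), 0 °C
Reagents that add atoms: none
Why: Acid-catalysed E1 dehydration of the γ-alkoxy allylic alcohol through an oxygen-stabilised allyl cation gives a cyclohexadienyl enol ether, which DDQ dehydrogenates (hydride abstraction, then proton loss) to the benzo ring of unit B, erasing C4 and C6 and leaving C2 and C3 untouched.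

Step 13
Reactants: 19 methyl (2R,3R)-3-ArC-2-(4-methoxyphenyl)-2,3-dihydrobenzofuran-6-carboxylate
Product: 20 [(2R,3R)-3-ArC-2-(4-methoxyphenyl)-2,3-dihydrobenzofuran-6-yl]methanol
Conditions: iBu2AlH (3 equiv), CH2Cl2, −78 → 0 °C; then H2O
Reagents that add atoms: none
Why: Hydride reduction of the aryl ester to the benzylic alcohol with diisobutylaluminium hydride, with no other reducible group present.

Step 14
Reactants: 20 [(2R,3R)-3-ArC-2-(4-methoxyphenyl)-2,3-dihydrobenzofuran-6-yl]methanol
Product: 21 (2R,3R)-3-ArC-2-(4-methoxyphenyl)-2,3-dihydrobenzofuran-6-carbaldehyde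
Conditions: MnO2 (20 equiv), CH2Cl2, rt
Reagents that add atoms: none
Why: MnO2 oxidises the benzylic alcohol selectively to the aldehyde without over-oxidation.

Step 15
Reactants: 21 (2R,3R)-3-ArC-2-(4-methoxyphenyl)-2,3-dihydrobenzofuran-6-carbaldehyde
Product: 22 (2R,3R)-6-ethenyl-3-ArC-2-(4-methoxyphenyl)-2,3-dihydrobenzofuran
Conditions: Ph3PCH3Br, KOtBu, THF, 0 °C → rt
Reagents that add atoms: methyltriphenylphosphonium bromide, C[P+](c1ccccc1)(c1ccccc1)c1ccccc1.[Br-]
Why: Wittig methylenation of the non-enolisable aryl aldehyde gives the styrene needed for the union.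

**Unit A**

Step 16
Reactants: 23 5-bromo-2-hydroxy-3-methoxybenzaldehyde; 3 4-methoxybenzyl chloride
Product: 24 5-bromo-3-methoxy-2-(4-methoxybenzyloxy)benzaldehyde
Conditions: K2CO3, nBu4NI (cat.), DMF, 60 °C
Reagents that add atoms: none
Why: Williamson etherification of the phenol installs the benzylic CH2 that becomes C2 of unit A.

Step 17
Reactants: 24 5-bromo-3-methoxy-2-(4-methoxybenzyloxy)benzaldehyde; 6 3,5-dimethoxyphenylmagnesium bromide
Product: 25 [5-bromo-3-methoxy-2-(4-methoxybenzyloxy)phenyl](3,5-dimethoxyphenyl)methanol (racemic)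
Conditions: 6 (1.2 equiv, THF solution from step 3), THF, 0 °C; then H2O
Reagents that add atoms: none
Why: Grignard addition to the aldehyde, chemoselective over the aryl bromide at 0 °C.

Step 18
Reactants: 25 [5-bromo-3-methoxy-2-(4-methoxybenzyloxy)phenyl](3,5-dimethoxyphenyl)methanol
Product: 26 [5-bromo-3-methoxy-2-(4-methoxybenzyloxy)phenyl](3,5-dimethoxyphenyl)methanone
Conditions: Dess–Martin periodinane, CH2Cl2, rt
Reagents that add atoms: none
Why: Dess–Martin oxidation of the benzhydrol to the benzophenone under neutral conditions.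

Step 19
Reactants: 26 [5-bromo-3-methoxy-2-(4-methoxybenzyloxy)phenyl](3,5-dimethoxyphenyl)methanone
Product: 27 [5-bromo-3-methoxy-2-(4-methoxybenzyloxy)phenyl](3,5-dimethoxyphenyl)methanone hydrazone (E/Z mixture)
Conditions: N2H4·H2O (10 equiv), AcOH (cat.), EtOH, 80 °C
Reagents that add atoms: hydrazine (used as the monohydrate), NN
Why: Hydrazone condensation of a mono-ortho-substituted benzophenone, which should proceed under standard conditions.

Step 20
Reactants: 27 [5-bromo-3-methoxy-2-(4-methoxybenzyloxy)phenyl](3,5-dimethoxyphenyl)methanone hydrazone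
Product: 29 (2R,3S)-5-bromo-3-(3,5-dimethoxyphenyl)-7-methoxy-2-(4-methoxyphenyl)-2,3-dihydrobenzofuran (cis), via diaryldiazomethane 28 (not isolated)
Conditions: MnO2 (8 equiv), MeCN, 0 °C; then Rh2(S-PTAD)4 (1 mol %), 0 °C → rt
Reagents that add atoms: none
Why: Hydrazone dehydrogenation followed by enantioselective intramolecular dirhodium-carbene C–H insertion, by the mechanism of step 7; the catalyst sets C3 (S) and the concerted insertion gives the cis isomer (2R).

Step 21
Reactants: 29 (2R,3S)-5-bromo-3-(3,5-dimethoxyphenyl)-7-methoxy-2-(4-methoxyphenyl)-2,3-dihydrobenzofuran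
Product: 30 (2S,3S)-5-bromo-3-(3,5-dimethoxyphenyl)-7-methoxy-2-(4-methoxyphenyl)-2,3-dihydrobenzofuran (trans)
Conditions: CF3CO2H, CH2Cl2, 0 °C → rt
Reagents that add atoms: none
Why: Acid-catalysed C2 epimerisation by reversible opening to the 4-methoxybenzylic cation and re-closure to the trans isomer (2S), with C3 unchanged.

**Union and deprotection**

Step 22
Reactants: 22 (2R,3R)-6-ethenyl-3-ArC-2-(4-methoxyphenyl)-2,3-dihydrobenzofuran; 30 (2S,3S)-5-bromo-3-(3,5-dimethoxyphenyl)-7-methoxy-2-(4-methoxyphenyl)-2,3-dihydrobenzofuran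
Product: 31 (2S,3S)-3-(3,5-dimethoxyphenyl)-7-methoxy-2-(4-methoxyphenyl)-5-[(E)-2-[(2R,3R)-3-ArC-2-(4-methoxyphenyl)-2,3-dihydrobenzofuran-6-yl]ethenyl]-2,3-dihydrobenzofuran (nona-O-methyl ether of the target)
Conditions: Pd(P(tBu)3)2 (5 mol %), Cy2NMe (1.5 equiv), toluene, 90 °C
Reagents that add atoms: none
Why: Mizoroki–Heck reaction, in which zerovalent palladium with P(tBu)3 inserts into the electron-rich aryl bromide, the aryl group adds to the unsubstituted terminus of the styrene and syn β-hydride elimination gives the E-stilbene.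

Step 23
Reactants: 31 nona-O-methyl ether of the target
Product: 32 CNP0265934.1
Conditions: BBr3 (30 equiv), CH2Cl2, −78 °C → rt; then H2O, 0 °C
Reagents that add atoms: none
Why: BBr3 cleaves all nine aryl methyl ethers by Lewis-acid activation and bromide attack on methyl; any reversible opening of a dihydrofuran C2–O bond should re-close to the trans isomer dictated by the unaffected C3 centre, so the six stereocentres are retained.

**Compound list**

1 | 2-bromo-4,6-dimethoxybenzaldehyde | O=Cc1c(Br)cc(OC)cc1OC | starting material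
2 | 2-bromo-6-hydroxy-4-methoxybenzaldehyde | O=Cc1c(Br)cc(OC)cc1O | intermediate
3 | 4-methoxybenzyl chloride | COc1ccc(CCl)cc1 | starting material
4 | 2-bromo-4-methoxy-6-(4-methoxybenzyloxy)benzaldehyde | O=Cc1c(Br)cc(OC)cc1OCc1ccc(OC)cc1 | intermediate
5 | 1-bromo-3,5-dimethoxybenzene | COc1cc(Br)cc(OC)c1 | starting material
6 | 3,5-dimethoxyphenylmagnesium bromide (titrated THF solution) | COc1cc(OC)cc([Mg]Br)c1 | intermediate
7 | [2-bromo-4-methoxy-6-(4-methoxybenzyloxy)phenyl](3,5-dimethoxyphenyl)methanol (racemic) | OC(c1cc(OC)cc(OC)c1)c1c(Br)cc(OC)cc1OCc1ccc(OC)cc1 | intermediate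
8 | [2-bromo-4-methoxy-6-(4-methoxybenzyloxy)phenyl](3,5-dimethoxyphenyl)methanone | O=C(c1cc(OC)cc(OC)c1)c1c(Br)cc(OC)cc1OCc1ccc(OC)cc1 | intermediate
9 | hydrazone of 8 (E/Z mixture) | NN=C(c1cc(OC)cc(OC)c1)c1c(Br)cc(OC)cc1OCc1ccc(OC)cc1 | intermediate
10 | [2-bromo-4-methoxy-6-(4-methoxybenzyloxy)phenyl](3,5-dimethoxyphenyl)diazomethane (not isolated) | [N-]=[N+]=C(c1cc(OC)cc(OC)c1)c1c(Br)cc(OC)cc1OCc1ccc(OC)cc1 | intermediate
11 | (2R,3S)-4-bromo-3-(3,5-dimethoxyphenyl)-6-methoxy-2-(4-methoxyphenyl)-2,3-dihydrobenzofuran (cis) | Brc1cc(OC)cc2c1[C@H](c1cc(OC)cc(OC)c1)[C@H](c1ccc(OC)cc1)O2 | intermediate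
12 | (2S,3S)-4-bromo-3-(3,5-dimethoxyphenyl)-6-methoxy-2-(4-methoxyphenyl)-2,3-dihydrobenzofuran (trans) | Brc1cc(OC)cc2c1[C@H](c1cc(OC)cc(OC)c1)[C@@H](c1ccc(OC)cc1)O2 | intermediate
13 | (E)-2-(4-methoxyphenyl)vinylboronic acid | COc1ccc(/C=C/B(O)O)cc1 | starting material
14 | (2S,3S)-3-(3,5-dimethoxyphenyl)-6-methoxy-2-(4-methoxyphenyl)-4-[(E)-2-(4-methoxyphenyl)ethenyl]-2,3-dihydrobenzofuran | COc1ccc(/C=C/c2cc(OC)cc3c2[C@H](c2cc(OC)cc(OC)c2)[C@@H](c2ccc(OC)cc2)O3)cc1 | intermediate
15 | methyl 3,5-dioxocyclohexane-1-carboxylate | COC(=O)C1CC(=O)CC(=O)C1 | starting material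
16 | methyl (2R,3R)-3-ArC-2-(4-methoxyphenyl)-4-oxo-2,3,4,5,6,7-hexahydrobenzofuran-6-carboxylate (both C6 epimers) | COC(=O)C1CC(=O)C2=C(C1)O[C@@H](c1ccc(OC)cc1)[C@@H]2c1cc(OC)cc2c1[C@H](c1cc(OC)cc(OC)c1)[C@@H](c1ccc(OC)cc1)O2 | intermediate
17 | methyl (2R,3R)-3-ArC-4-hydroxy-2-(4-methoxyphenyl)-2,3,4,5,6,7-hexahydrobenzofuran-6-carboxylate (C4/C6 epimer mixture) | COC(=O)C1CC(O)C2=C(C1)O[C@@H](c1ccc(OC)cc1)[C@@H]2c1cc(OC)cc2c1[C@H](c1cc(OC)cc(OC)c1)[C@@H](c1ccc(OC)cc1)O2 | intermediate
18 | methyl (2R,3R)-3-ArC-2-(4-methoxyphenyl)-2,3,6,7-tetrahydrobenzofuran-6-carboxylate (dienol ether, drawn as one of the double-bond isomers; not isolated) | COC(=O)C1C=CC2=C(C1)O[C@@H](c1ccc(OC)cc1)[C@@H]2c1cc(OC)cc2c1[C@H](c1cc(OC)cc(OC)c1)[C@@H](c1ccc(OC)cc1)O2 | intermediate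
19 | methyl (2R,3R)-3-ArC-2-(4-methoxyphenyl)-2,3-dihydrobenzofuran-6-carboxylate | COC(=O)c1ccc2c(c1)O[C@@H](c1ccc(OC)cc1)[C@@H]2c1cc(OC)cc2c1[C@H](c1cc(OC)cc(OC)c1)[C@@H](c1ccc(OC)cc1)O2 | intermediate
20 | [(2R,3R)-3-ArC-2-(4-methoxyphenyl)-2,3-dihydrobenzofuran-6-yl]methanol | OCc1ccc2c(c1)O[C@@H](c1ccc(OC)cc1)[C@@H]2c1cc(OC)cc2c1[C@H](c1cc(OC)cc(OC)c1)[C@@H](c1ccc(OC)cc1)O2 | intermediate
21 | (2R,3R)-3-ArC-2-(4-methoxyphenyl)-2,3-dihydrobenzofuran-6-carbaldehyde | O=Cc1ccc2c(c1)O[C@@H](c1ccc(OC)cc1)[C@@H]2c1cc(OC)cc2c1[C@H](c1cc(OC)cc(OC)c1)[C@@H](c1ccc(OC)cc1)O2 | intermediate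
22 | (2R,3R)-6-ethenyl-3-ArC-2-(4-methoxyphenyl)-2,3-dihydrobenzofuran | C=Cc1ccc2c(c1)O[C@@H](c1ccc(OC)cc1)[C@@H]2c1cc(OC)cc2c1[C@H](c1cc(OC)cc(OC)c1)[C@@H](c1ccc(OC)cc1)O2 | intermediate
23 | 5-bromo-2-hydroxy-3-methoxybenzaldehyde | COc1cc(Br)cc(C=O)c1O | starting material
24 | 5-bromo-3-methoxy-2-(4-methoxybenzyloxy)benzaldehyde | COc1ccc(COc2c(C=O)cc(Br)cc2OC)cc1 | intermediate
25 | [5-bromo-3-methoxy-2-(4-methoxybenzyloxy)phenyl](3,5-dimethoxyphenyl)methanol (racemic) | COc1ccc(COc2c(OC)cc(Br)cc2C(O)c2cc(OC)cc(OC)c2)cc1 | intermediate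
26 | [5-bromo-3-methoxy-2-(4-methoxybenzyloxy)phenyl](3,5-dimethoxyphenyl)methanone | COc1ccc(COc2c(OC)cc(Br)cc2C(=O)c2cc(OC)cc(OC)c2)cc1 | intermediate
27 | hydrazone of 26 (E/Z mixture) | COc1ccc(COc2c(OC)cc(Br)cc2C(=NN)c2cc(OC)cc(OC)c2)cc1 | intermediate
28 | [5-bromo-3-methoxy-2-(4-methoxybenzyloxy)phenyl](3,5-dimethoxyphenyl)diazomethane (not isolated) | COc1ccc(COc2c(OC)cc(Br)cc2C(=[N+]=[N-])c2cc(OC)cc(OC)c2)cc1 | intermediate
29 | (2R,3S)-5-bromo-3-(3,5-dimethoxyphenyl)-7-methoxy-2-(4-methoxyphenyl)-2,3-dihydrobenzofuran (cis) | COc1ccc([C@@H]2Oc3c(OC)cc(Br)cc3[C@@H]2c2cc(OC)cc(OC)c2)cc1 | intermediate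
30 | (2S,3S)-5-bromo-3-(3,5-dimethoxyphenyl)-7-methoxy-2-(4-methoxyphenyl)-2,3-dihydrobenzofuran (trans) | COc1ccc([C@H]2Oc3c(OC)cc(Br)cc3[C@@H]2c2cc(OC)cc(OC)c2)cc1 | intermediate
31 | nona-O-methyl ether of the target (name as in step 22) | COc1ccc([C@H]2Oc3c(OC)cc(/C=C/c4ccc5c(c4)O[C@@H](c4ccc(OC)cc4)[C@@H]5c4cc(OC)cc5c4[C@H](c4cc(OC)cc(OC)c4)[C@@H](c4ccc(OC)cc4)O5)cc3[C@@H]2c2cc(OC)cc(OC)c2)cc1 | intermediate
32 | CNP0265934.1, 5-[(2S,3S)-5-[(E)-2-[(2R,3R)-3-[(2S,3S)-3-(3,5-dihydroxyphenyl)-6-hydroxy-2-(4-hydroxyphenyl)-2,3-dihydrobenzofuran-4-yl]-2-(4-hydroxyphenyl)-2,3-dihydrobenzofuran-6-yl]ethenyl]-7-hydroxy-2-(4-hydroxyphenyl)-2,3-dihydrobenzofuran-3-yl]benzene-1,3-diol | Oc1ccc([C@H]2Oc3c(O)cc(/C=C/c4ccc5c(c4)O[C@@H](c4ccc(O)cc4)[C@@H]5c4cc(O)cc5c4[C@H](c4cc(O)cc(O)c4)[C@@H](c4ccc(O)cc4)O5)cc3[C@@H]2c2cc(O)cc(O)c2)cc1 | target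

**Step count**

Total: 23 steps. Longest linear sequence: 16 steps (steps 1, 2 and 4–15, then 22 and 23, from 2-bromo-4,6-dimethoxybenzaldehyde). The unit A branch (steps 16–21) is 6 steps, and the Grignard solution of step 3 feeds steps 4 and 17.

**Three steps most likely to fail**

First, step 10. The radical may discriminate poorly between the two alkene faces, since shielding by the C3 aryl group of unit C is the only control element. Direct anodic oxidation of the electron-rich stilbene may compete with mediator turnover. The 4-methoxybenzylic cation may also be intercepted by the neighbouring 3,5-dimethoxyphenyl ring in a seven-membered Friedel–Crafts closure before the enol oxygen reaches it. The fallback sets out from 15 and 14 and comes back to the route at 16. Diazo transfer to 15 (4-acetamidobenzenesulfonyl azide, Et3N, MeCN, 0 °C) should give methyl 4-diazo-3,5-dioxocyclohexane-1-carboxylate F1. Decomposition of F1 with Rh2(OAc)4 (2 mol %) in fluorobenzene at 60 °C in the presence of 14 is expected to give 16 by the known formal [3+2] cycloaddition of cyclic 2-diazo-1,3-dione carbenoids with electron-rich aryl alkenes. The same two bonds form with the same regiochemistry, because the carbenoid carbon bonds to the alkene carbon remote from the donor aryl group and the zwitterion collapses through oxygen. No oxidant is present and the cationic centre is short-lived. The metal-bound electrophile is also bulkier, which should sharpen the facial preference.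

Second, step 12. The ionised allylic alcohol is an oxocarbenium ion at C7a, so traces of water would open the new dihydrofuran ring to a cyclohexenone and destroy unit B; the dienol ether may also decompose before it is oxidised. The fallback sets out from 16 and comes back at 19, and it avoids the allylic alcohol altogether. Aerobic dehydrogenation of 16 (Pd(O2CCF3)2 5 mol %, 2-(dimethylamino)pyridine, TsOH cat., O2, DMSO, 80 °C) should aromatise the cyclohexenone directly to the phenol methyl (2R,3R)-3-ArC-4-hydroxy-2-(4-methoxyphenyl)-2,3-dihydrobenzofuran-6-carboxylate F2. Triflation (Tf2O, pyridine, CH2Cl2, 0 °C) gives methyl (2R,3R)-3-ArC-2-(4-methoxyphenyl)-4-(trifluoromethylsulfonyloxy)-2,3-dihydrobenzofuran-6-carboxylate F3. Palladium-catalysed formate reduction (Pd(OAc)2, dppf, HCO2H, Et3N, DMF, 60 °C) then removes the C4 oxygen and gives 19.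

Third, step 23. Under BBr3 and the HBr it releases, the electron-rich stilbene may be protonated and consumed by hydrobromination, by cyclisation onto neighbouring arenes or by oligomerisation before all nine ethers are cleaved. The fallback sets out from 21 and 30 and comes back at 32; it removes the methyl groups before the stilbene exists. BBr3 in CH2Cl2 should convert 21 into (2R,3R)-3-[(2S,3S)-3-(3,5-dihydroxyphenyl)-6-hydroxy-2-(4-hydroxyphenyl)-2,3-dihydrobenzofuran-4-yl]-2-(4-hydroxyphenyl)-2,3-dihydrobenzofuran-6-carbaldehyde F4. Wittig methylenation with excess ylide (Ph3PCH3Br, KOtBu, THF; the phenoxides are spectators) gives 5-[(2S,3S)-4-[(2R,3R)-6-ethenyl-2-(4-hydroxyphenyl)-2,3-dihydrobenzofuran-3-yl]-6-hydroxy-2-(4-hydroxyphenyl)-2,3-dihydrobenzofuran-3-yl]benzene-1,3-diol F5. BBr3 converts 30 into 5-[(2S,3S)-5-bromo-7-hydroxy-2-(4-hydroxyphenyl)-2,3-dihydrobenzofuran-3-yl]benzene-1,3-diol F6. A Heck reaction of F5 with F6 (Pd(OAc)2, P(o-tolyl)3, Et3N, DMF, 100 °C), which tolerates free phenols, then gives 32 directly.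

**Further compounds**

F1 | step 10 | methyl 4-diazo-3,5-dioxocyclohexane-1-carboxylate | COC(=O)C1CC(=O)C(=[N+]=[N-])C(=O)C1
F2 | step 12 | methyl (2R,3R)-3-ArC-4-hydroxy-2-(4-methoxyphenyl)-2,3-dihydrobenzofuran-6-carboxylate | COC(=O)c1cc(O)c2c(c1)O[C@@H](c1ccc(OC)cc1)[C@@H]2c1cc(OC)cc2c1[C@H](c1cc(OC)cc(OC)c1)[C@@H](c1ccc(OC)cc1)O2
F3 | step 12 | methyl (2R,3R)-3-ArC-2-(4-methoxyphenyl)-4-(trifluoromethylsulfonyloxy)-2,3-dihydrobenzofuran-6-carboxylate | COC(=O)c1cc(OS(=O)(=O)C(F)(F)F)c2c(c1)O[C@@H](c1ccc(OC)cc1)[C@@H]2c1cc(OC)cc2c1[C@H](c1cc(OC)cc(OC)c1)[C@@H](c1ccc(OC)cc1)O2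
F4 | step 23 | (2R,3R)-3-[(2S,3S)-3-(3,5-dihydroxyphenyl)-6-hydroxy-2-(4-hydroxyphenyl)-2,3-dihydrobenzofuran-4-yl]-2-(4-hydroxyphenyl)-2,3-dihydrobenzofuran-6-carbaldehyde | O=Cc1ccc2c(c1)O[C@@H](c1ccc(O)cc1)[C@@H]2c1cc(O)cc2c1[C@H](c1cc(O)cc(O)c1)[C@@H](c1ccc(O)cc1)O2
F5 | step 23 | 5-[(2S,3S)-4-[(2R,3R)-6-ethenyl-2-(4-hydroxyphenyl)-2,3-dihydrobenzofuran-3-yl]-6-hydroxy-2-(4-hydroxyphenyl)-2,3-dihydrobenzofuran-3-yl]benzene-1,3-diol | C=Cc1ccc2c(c1)O[C@@H](c1ccc(O)cc1)[C@@H]2c1cc(O)cc2c1[C@H](c1cc(O)cc(O)c1)[C@@H](c1ccc(O)cc1)O2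
F6 | step 23 | 5-[(2S,3S)-5-bromo-7-hydroxy-2-(4-hydroxyphenyl)-2,3-dihydrobenzofuran-3-yl]benzene-1,3-diol | Oc1ccc([C@H]2Oc3c(O)cc(Br)cc3[C@@H]2c2cc(O)cc(O)c2)cc1
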